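The vessel is closed and stirred, and each step with J turns one J into one Z: D + J <-> Z + X, X + J <-> Z + E, then E on to L and G with J, or to Q without it.

| flask | D | J | remark | time |
|---|---|---|---|---|
| noon | 0.40 M | 1.6 M | run made earlier |  |
| dusk | 1.6 M | 1.6 M | run made earlier |  |
| flask | 0.80 M | 1.60 M |  | 5.0 h |

- noon (time / h: X / %, E / %): 0.500: 43, 17; 1.00: 47, 21; 1.50: 50, 18; 2.50: 45, 20; 3.00: 48, 21; 4.00: 47, 20
- dusk (time / h: X / %, E / %): 0.333: 48, 7; 0.500: 52, 5; 0.667: 56, 3; 1.00: 53, 7; 1.50: 55, 3; 2.50: 57, 5; 4.00: 56, 5

(scatter of a reading: 1.5 percentage points)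

- candidate steps: D + J <-> Z + X; X + J <-> Z + E; E + J <-> Z + L; L + J <-> Z + G; E <-> Q

- equivalents of J to D, everything else as given, that leave most X at 5.0 h
- the amount of X then, in percent of the D charged
- the amount of X with the amounts as given

Read both runs as equilibria, since their last four readings stand flat within the scatter. Divide the first two equilibria: J and Z cancel. From dusk take X 55.2 % and E 5.00 %, count the gap as D, and [X][X]/([D][E]) comes to 15.4: the exchange quotient, the equilibrium constant for D and E going to two X, as read from these readings.

Now reckon what is left beside X. Let c be the followers L, G and Q per E. With m and c held, the remainder is least when [D] equals E and its followers together, and remainder over X is then 2√((1+c)/m).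

Solve two extremes. With no followers, X peaks at 66.2 %. If noon's whole gap followed E (X 47.5 %, E 19.8 %), c is 1.66 and the peak 54.6 %. But m puts noon's D at 7.44 %, so part of that gap is D, and this flask has half noon's J per D. Commit to the middle, 60.4 %. Dusk holds more D than E, noon less, so put the best charge between 1.00 and 4.00 equiv.

The forecast, holding that “both runs are at equilibrium”, gives 1.6 equiv, 59 % and 58 %.

The flask gives 58.7 %, and 59.9 % at 1.57 equiv; left ten times as long, it holds 57.0 %. Its followers at the end make c 0.967, and m then puts the peak of X at 58.3 %.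

    D + J ⇌ Z + X (K = 4.50, k = 0.00123 /M/s)
    X + J ⇌ Z + E (K = 0.279, k = 0.00228 /M/s)
    E + J ⇌ Z + L (K = 0.545, k = 0.00110 /M/s)
    L + J ⇌ Z + G (K = 2.45, k = 5.60 × 10⁻⁵ /M/s)
    E ⇌ Q (K = 0.330, k = 0.00232 /s)

Take the neighbour charged with 0.40 M of J: its D 58.8 % and X 38.9 % leave E at 1.67 % by m. The computed flask holds 1.60 %.

The data were computed with constants of no real substance, and the scatter is random.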